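C1–C15 follow farnesol numbering (C13–C15 are added later). The lactone atoms are O1′, C2′(=O), C3′, C4′, C5′H2 and C6′H, where C5′ = C1, C6′ = C2, C4′ = C14 and C3′ = C15.
Cuts, in order: the O–O group (Schenck ene on the C6=C7 alkene); C3′–CH3 (enolate methylation); then C2′–C3′ and C4′–C5′ together, which opens the δ-lactone and the 14-membered ring at once to an acyclic chain; C13–C14 (B-alkyl Suzuki). What remains is (2E,6E)-farnesol.
Enabling feature: the δ-lactone bridges C4′ and C6′ of the carbocycle. O1′ on C6′ can therefore carry C2′ as an acyl-type radical while the adjacent C5′H2 carries a leaving group. This 1,4 radical/electrophile pair matches the alkene carbons C3′=C4′ of a 2-alkylacrolein at the other chain end; the formyl group on C4′ is a helper.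
Forward: both chain ends are functionalised. One photoredox event then closes a 16-membered macrolactone (C2′–C3′), which contracts across the ring (C4′–C5′) to the 14-membered carbocycle plus δ-lactone. The helper formyl is removed, and the methyl and OOH groups are added last.
Stereochemistry: two Sharpless epoxidations with L-(+)-DET give the C10/C11 epoxide and, after Payne inversion at C2, the C2/C3 diol. C4′ is set from C6′ in the transannular alkylation and kept in the decarbonylation. C3′ comes from anti (also thermodynamic) methylation, and C6–OOH from peripheral attack of singlet oxygen.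

Key step: step 15

Step 1
Reactants: 1 (2E,6E)-farnesol
Product: 2 farnesyl TBS ether
Conditions: TBSCl, imidazole, DMF, 0 °C to rt
Reagents that add atoms: tert-butyldimethylsilyl chloride CC(C)(C)[Si](C)(C)Cl
Why: Routine silylation masks the allylic alcohol with a group that, unlike an allylic ester, is inert in the later palladium-catalysed coupling.

Step 2
Reactants: 2 farnesyl TBS ether
Product: 3 (2E,6E,10E)-12-hydroxyfarnesyl TBS ether
Conditions: SeO2 (cat.), t-BuOOH, salicylic acid (cat.), CH2Cl2, 0 °C to rt
Reagents that add atoms: tert-butyl hydroperoxide CC(C)(C)OO (oxygen relayed by SeO2 O=[Se]=O)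
Why: Catalytic Riley allylic oxidation (ene reaction, then [2,3]-shift) attacks the most electron-rich and least hindered terminal isopropylidene group and should give the (E)-allylic alcohol.

Step 3
Reactants: 3 (2E,6E,10E)-12-hydroxyfarnesyl TBS ether
Product: 4 (10S,11S)-epoxy alcohol
Conditions: Ti(OiPr)4 (cat.), L-(+)-diethyl tartrate (cat.), t-BuOOH, 4 Å MS, CH2Cl2, −20 °C
Reagents that add atoms: tert-butyl hydroperoxide CC(C)(C)OO
Why: Sharpless asymmetric epoxidation is directed by the C12 hydroxyl, so only C10=C11 reacts, and L-(+)-DET should set both epoxide centres as (10S,11S).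

Step 4
Reactants: 4 (10S,11S)-epoxy alcohol
Product: 5 epoxy aldehyde
Conditions: TEMPO (cat.), PhI(OAc)2, CH2Cl2, rt
Reagents that add atoms: none
Why: Oxoammonium (TEMPO) oxidation stops at the aldehyde under nearly neutral conditions; C11 is quaternary and cannot epimerise (its descriptor becomes 11R by priority change only).

Step 5
Reactants: 5 epoxy aldehyde
Product: 6 vinyl epoxide
Conditions: Ph3PCH3Br, KN(SiMe3)2, THF, −78 °C to 0 °C
Reagents that add atoms: methyltriphenylphosphonium bromide C[P+](c1ccccc1)(c1ccccc1)c1ccccc1.[Br-]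
Why: Wittig methylenation of the non-enolisable aldehyde adds C13 as the only monosubstituted alkene of the molecule.

Step 6
Reactants: 7 acrolein diethyl acetal
Product: 9 2-bromo-3,3-diethoxyprop-1-ene, via dibromide 8 (not isolated)
Conditions: Br2, CH2Cl2, 0 °C; then KOtBu, THF, 0 °C to rt
Reagents that add atoms: bromine BrBr
Why: Alkene bromination followed by E2 loss of HBr (the more acidic H next to the acetal, with the terminal bromide as leaving group) gives the masked 2-bromoacrolein.

Step 7
Reactants: 6 vinyl epoxide; 9 2-bromo-3,3-diethoxyprop-1-ene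
Product: 11 masked 2-alkylacrolein TBS ether, via B-alkyl-9-BBN 10 (not isolated)
Conditions: 9-BBN, THF, 0 °C to rt; then 9, Pd(dppf)Cl2 (5 mol %), AsPh3, Cs2CO3, DMF/H2O, rt
Reagents that add atoms: none
Why: 9-BBN hydroborates only the monosubstituted alkene at its terminus (boron ends three carbons from the epoxide oxygen, so no β-elimination is possible), and B-alkyl Suzuki–Miyaura coupling forms C13–C14.

Step 8
Reactants: 11 masked 2-alkylacrolein TBS ether
Product: 12 allylic alcohol
Conditions: Bu4NF, THF, 0 °C to rt
Reagents that add atoms: none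
Why: Fluoride desilylation frees the C1 alcohol without touching the acetal, epoxide or alkenes.

Step 9
Reactants: 12 allylic alcohol
Product: 13 (2S,3S,10S,11S)-bis-epoxy alcohol
Conditions: Ti(OiPr)4 (cat.), L-(+)-diethyl tartrate (cat.), t-BuOOH, 4 Å MS, CH2Cl2, −20 °C
Reagents that add atoms: tert-butyl hydroperoxide CC(C)(C)OO
Why: A second Sharpless asymmetric epoxidation reaches only the allylic C2=C3 alkene and should give the (2S,3S)-epoxide under reagent control.

Step 10
Reactants: 13 (2S,3S,10S,11S)-bis-epoxy alcohol
Product: 15 (2R,3S)-triol, via Payne epoxide 14 (not isolated)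
Conditions: NaOH (0.5 M aq), t-BuOH, 70 °C
Reagents that add atoms: water O
Why: Payne rearrangement inverts C2 and keeps the C3–O bond; hydroxide then opens the far more reactive terminal epoxide at C1 to give the anti C2/C3 diol, while the isolated trisubstituted epoxide and the acetal are inert to base.

Step 11
Reactants: 15 (2R,3S)-triol
Product: 16 primary tosylate
Conditions: TsCl, Et3N, Bu2SnO (2 mol %), CH2Cl2, 0 °C
Reagents that add atoms: p-toluenesulfonyl chloride Cc1ccc(cc1)S(=O)(=O)Cl
Why: Stannylene-catalysed monotosylation of a terminal 1,2-diol is selective for the primary hydroxyl and installs the leaving group on C5′.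

Step 12
Reactants: 16 primary tosylate
Product: 17 2-alkylacrolein hydroxy tosylate
Conditions: PPTS (cat.), acetone/H2O, rt
Reagents that add atoms: water O
Why: The allylic-type acetal hydrolyses under very mild acid that should leave the trisubstituted epoxide and the tosylate intact.

Step 13
Reactants: 17 2-alkylacrolein hydroxy tosylate
Product: 18 methyl oxalate
Conditions: ClC(O)CO2Me, pyridine, CH2Cl2, −20 °C
Reagents that add atoms: methyl chlorooxoacetate COC(=O)C(=O)Cl
Why: Acylation with the reactive acid chloride takes the secondary C6′ hydroxyl and leaves the tertiary alcohol free for steric reasons; the carbonyl carbon attached to O1′ is the future C2′.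

Step 14
Reactants: 18 methyl oxalate
Product: 19 cesium oxalate
Conditions: CsOH (1.0 equiv, aq), THF, 0 °C; used at once
Reagents that add atoms: cesium hydroxide [Cs+].[OH-]
Why: One equivalent of hydroxide saponifies the unhindered, doubly activated methyl ester of the mixed oxalate within minutes and delivers the oxidisable carboxylate.

Step 15
Reactants: 19 cesium oxalate
Product: 22 bicyclic formyl lactone, via alkoxycarbonyl radical 20 (not isolated), via macrolactone enolate 21 (not isolated)
Conditions: [Ir(dF(CF3)ppy)2(dtbbpy)]PF6 (2 mol %), Cs2CO3 (0.5 equiv), degassed DMSO, 1 mM by slow addition, 450 nm LEDs, 25 °C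
Reagents that add atoms: none
Why: Proposed new method: the excited iridium photocatalyst oxidises the oxalate carboxylate, loss of CO2 leaves the secondary alkoxycarbonyl radical 20 (a second decarboxylation is slow because it would give a secondary radical flanked by two C–O bonds), and this nucleophilic σ-radical attacks the unsubstituted CH2 terminus of the 2-alkylacrolein in a 16-endo-trig macrolactonisation that makes C2′–C3′. The tertiary α-formyl radical is reduced by the divalent iridium complex to the cesium enolate 21, which displaces the primary tosylate across the ring in a 6-exo-tet C-alkylation that makes C4′–C5′, so the 14-membered carbocycle and the δ-lactone arise together in a redox-neutral process. The closest known reaction types are photoredox generation of alkoxycarbonyl radicals from cesium oxalates with Giese addition or 5-exo cyclisation, endo-selective radical macrocyclisation onto acceptor termini, and radical addition–polar cyclisation cascades onto tethered alkyl (pseudo)halides; their union in a macrocyclic setting is what is new. The only new stereocentre, quaternary C4′, is set in the alkylation under control of C6′, because in the chair-like transition state the two bonds of the eleven-atom bridge (on C4′ and C6′) lie equatorial and cis while the small formyl group goes axial. Chemoselectivity rests on polarity (the radical prefers the electron-poor terminal alkene, and the trisubstituted alkene offers only a mismatched 7-exo closure), on high dilution against oligomerisation, and on ring size (O-alkylation would need an eight-membered ring); Cs2CO3 re-forms the enolate should it be protonated.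

Step 16
Reactants: 22 bicyclic formyl lactone
Product: 23 nor-methyl bicyclic lactone
Conditions: RhCl(PPh3)3 (1.1 equiv), toluene, 110 °C
Reagents that add atoms: none
Why: Tsuji–Wilkinson decarbonylation (insertion into the formyl C–H bond, CO extrusion, reductive elimination) proceeds with retention at the migrating carbon, so hydrogen takes the axial place of the helper formyl group at C4′.

Step 17
Reactants: 23 nor-methyl bicyclic lactone
Product: 24 α-methyl bicyclic lactone
Conditions: LiN(iPr)2 (2.1 equiv), THF, −78 °C; MeI; then H2O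
Reagents that add atoms: iodomethane CI
Why: Lactone enolate alkylation should occur anti to the C4′ substituent to give the 3′,4′-trans (all-equatorial) isomer, which is also the thermodynamic one, so any epimer can be equilibrated with base.

Step 18
Reactants: 24 α-methyl bicyclic lactone
Product: 25 target CNP0319766.2
Conditions: O2, tetraphenylporphyrin (cat.), visible light, CH2Cl2, −20 °C
Reagents that add atoms: oxygen O=O
Why: In the Schenck ene reaction singlet oxygen attacks the only remaining alkene on its more crowded side; abstraction of a C7-methyl hydrogen places OOH on C6 and creates the exocyclic methylene, and attack on the outer face of the macrocycle should give the (6S) centre.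

Compound list
1 | (2E,6E)-farnesol | OC/C=C(C)/CC/C=C(C)/CCC=C(C)C | starting material
2 | (2E,6E)-farnesyl tert-butyldimethylsilyl ether | CC(C)(C)[Si](C)(C)OC/C=C(C)/CC/C=C(C)/CCC=C(C)C | intermediate
3 | (2E,6E,10E)-12-hydroxyfarnesyl TBS ether | CC(C)(C)[Si](C)(C)OC/C=C(C)/CC/C=C(C)/CC/C=C(C)/CO | intermediate
4 | (2E,6E,10S,11S)-10,11-epoxy-12-hydroxyfarnesyl TBS ether | CC(C)(C)[Si](C)(C)OC/C=C(C)/CC/C=C(C)/CC[C@@H]1O[C@@]1(C)CO | intermediate
5 | (10S,11R)-10,11-epoxy aldehyde (C12 = CHO, same spatial arrangement as 4) | CC(C)(C)[Si](C)(C)OC/C=C(C)/CC/C=C(C)/CC[C@@H]1O[C@@]1(C)C=O | intermediate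
6 | (10S,11S)-vinyl epoxide (C12=C13) | CC(C)(C)[Si](C)(C)OC/C=C(C)/CC/C=C(C)/CC[C@@H]1O[C@@]1(C)C=C | intermediate
7 | acrolein diethyl acetal (3,3-diethoxyprop-1-ene) | C=CC(OCC)OCC | starting material
8 | 2,3-dibromo-1,1-diethoxypropane | BrCC(Br)C(OCC)OCC | intermediate
9 | 2-bromo-3,3-diethoxyprop-1-ene | C=C(Br)C(OCC)OCC | intermediate
10 | B-alkyl-9-BBN (boron on C13) | CC(C)(C)[Si](C)(C)OC/C=C(C)/CC/C=C(C)/CC[C@@H]1O[C@@]1(C)CCB1C2CCCC1CCC2 | intermediate
11 | TBS ether with C14(=C15H2)CH(OEt)2 terminus (masked 2-alkylacrolein) | CC(C)(C)[Si](C)(C)OC/C=C(C)/CC/C=C(C)/CC[C@@H]1O[C@@]1(C)CCC(=C)C(OCC)OCC | intermediate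
12 | (2E,6E,10S,11S)-allylic alcohol | OC/C=C(C)/CC/C=C(C)/CC[C@@H]1O[C@@]1(C)CCC(=C)C(OCC)OCC | intermediate
13 | (2S,3S,6E,10S,11S)-2,3:10,11-bis-epoxy alcohol | OC[C@@H]1O[C@@]1(C)CC/C=C(C)/CC[C@@H]2O[C@@]2(C)CCC(=C)C(OCC)OCC | intermediate
14 | (2R,3S)-1,2-epoxy-3-ol (Payne isomer of 13) | C1O[C@H]1[C@@](C)(O)CC/C=C(C)/CC[C@@H]2O[C@@]2(C)CCC(=C)C(OCC)OCC | intermediate
15 | (2R,3S,6E,10S,11S)-1,2,3-triol | OC[C@@H](O)[C@@](C)(O)CC/C=C(C)/CC[C@@H]1O[C@@]1(C)CCC(=C)C(OCC)OCC | intermediate
16 | C1 tosylate of 15 | Cc1ccc(cc1)S(=O)(=O)OC[C@@H](O)[C@@](C)(O)CC/C=C(C)/CC[C@@H]1O[C@@]1(C)CCC(=C)C(OCC)OCC | intermediate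
17 | C1 tosylate, C2/C3 diol, 2-alkylacrolein terminus | Cc1ccc(cc1)S(=O)(=O)OC[C@@H](O)[C@@](C)(O)CC/C=C(C)/CC[C@@H]1O[C@@]1(C)CCC(=C)C=O | intermediate
18 | C2-O methyl oxalate of 17 | Cc1ccc(cc1)S(=O)(=O)OC[C@@H](OC(=O)C(=O)OC)[C@@](C)(O)CC/C=C(C)/CC[C@@H]1O[C@@]1(C)CCC(=C)C=O | intermediate
19 | cesium oxalate of 17 | [Cs+].Cc1ccc(cc1)S(=O)(=O)OC[C@@H](OC(=O)C(=O)[O-])[C@@](C)(O)CC/C=C(C)/CC[C@@H]1O[C@@]1(C)CCC(=C)C=O | intermediate
20 | secondary alkoxycarbonyl radical (radical on C2′) | Cc1ccc(cc1)S(=O)(=O)OC[C@@H](O[C]=O)[C@@](C)(O)CC/C=C(C)/CC[C@@H]1O[C@@]1(C)CCC(=C)C=O | intermediate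
21 | 16-membered macrolactone, cesium enolate of the C4′ aldehyde, tosyloxymethyl on C6′ | [Cs+].[O-]C=C1CC(=O)O[C@H](COS(=O)(=O)c2ccc(C)cc2)[C@@](C)(O)CC/C=C(C)/CC[C@@H]2O[C@@]2(C)CC1 | intermediate
22 | 14-membered carbocycle bridged C4′/C6′ by the δ-lactone; quaternary (S)-C4′ bearing CHO trans to the C6′–C3 bond | C1[C@@H]2O[C@@]2(C)CC[C@]2(C=O)C[C@@H](OC(=O)C2)[C@@](C)(O)CC/C=C(C)/C1 | intermediate
23 | same bicycle with (R)-C4′–H and C3′H2 | C1[C@@H]2O[C@@]2(C)CC[C@@H]2C[C@@H](OC(=O)C2)[C@@](C)(O)CC/C=C(C)/C1 | intermediate
24 | same bicycle with (S)-C3′–CH3 trans to the C4′ chain bond; E-C6=C7 alkene | C1[C@@H]2O[C@@]2(C)CC[C@@H]2C[C@@H](OC(=O)[C@H]2C)[C@@](C)(O)CC/C=C(C)/C1 | intermediate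
25 | CNP0319766.2 | C=C1CC[C@@H]2O[C@@]2(C)CC[C@@H]2C[C@@H](OC(=O)[C@H]2C)[C@@](C)(O)CC[C@@H]1OO | target

Total step count: 18. Longest linear sequence: 17 (steps 1–5 and 7–18).

Steps most likely to fail

Step 15. The alkoxycarbonyl radical may be lost to hydrogen abstraction from allylic positions, to slow loss of a second CO2, or to oligomerisation before the large ring closes. The enolate may also be quenched or aldolise before it alkylates. The fallback uses known chemistry and makes the bonds one at a time; it sets out from 17 and returns at 22. Intermolecular photoredox Giese addition of the methoxycarbonyl radical to the acrolein terminus of 17 (methyl N-phthalimidoyl oxalate, [Ru(bpy)3](PF6)2, Hantzsch ester, iPr2NEt, blue LEDs) should give the formyl methyl ester F1. Me3SnOH then cleaves the methyl ester to the seco acid F2. Shiina macrolactonisation (2-methyl-6-nitrobenzoic anhydride, DMAP, high dilution) onto the secondary alcohol gives the 16-membered lactone aldehyde F3. Cs2CO3 in DMF finally closes C4′–C5′ by transannular enolate alkylation to 22.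

Step 18. Hydrogen abstraction from C5 instead of the C7 methyl group (tertiary hydroperoxide) and poor facial selectivity at C6 can both erode the result. The fallback moves stereocontrol to a carbinol; it sets out from 24 and returns at 25. Photo-oxygenation followed at once by PPh3 reduction gives the epimeric exocyclic-methylene allylic alcohols F4, which are separated from the tertiary isomer. Dess–Martin oxidation gives the α-methylene ketone F5. Corey–Bakshi–Shibata reduction with the (S)-methyl oxazaborolidine and BH3·SMe2 gives the (6R)-allylic alcohol F6, and MsCl/Et3N gives the mesylate F7. SN2 displacement with 2-methoxyprop-2-yl hydroperoxide and CsOH in DMF inverts C6 to the peroxyketal F8, and aqueous acetic acid unmasks 25.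

Step 16. β-Hydride elimination from the tertiary alkyl–rhodium intermediate, or thermal or metal-induced isomerisation of the epoxide, may compete at 110 °C. The fallback replaces the metal step by a radical decarboxylation; it sets out from 22 and returns at 23. Pinnick oxidation (NaClO2, NaH2PO4, 2-methyl-2-butene) gives the carboxylic acid F9. Coupling with N-hydroxypyridine-2-thione (DCC) gives the Barton ester F10. Photolysis with t-BuSH (Barton decarboxylation) delivers hydrogen to the tertiary C4′ radical, expected from the less hindered axial direction, to give 23.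

Further compounds
F1 | step 15 | formyl methyl ester (C14 epimers), tosylate and diol as in 17 | Cc1ccc(cc1)S(=O)(=O)OC[C@@H](O)[C@@](C)(O)CC/C=C(C)/CC[C@@H]1O[C@@]1(C)CCC(C=O)CC(=O)OC
F2 | step 15 | seco acid | Cc1ccc(cc1)S(=O)(=O)OC[C@@H](O)[C@@](C)(O)CC/C=C(C)/CC[C@@H]1O[C@@]1(C)CCC(C=O)CC(=O)O
F3 | step 15 | 16-membered lactone aldehyde | O=CC1CC(=O)O[C@H](COS(=O)(=O)c2ccc(C)cc2)[C@@](C)(O)CC/C=C(C)/CC[C@@H]2O[C@@]2(C)CC1
F4 | step 18 | exocyclic-methylene allylic alcohols (C6 epimers) | C=C1CC[C@@H]2O[C@@]2(C)CC[C@@H]2C[C@@H](OC(=O)[C@H]2C)[C@@](C)(O)CCC1O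
F5 | step 18 | α-methylene ketone | C=C1CC[C@@H]2O[C@@]2(C)CC[C@@H]2C[C@@H](OC(=O)[C@H]2C)[C@@](C)(O)CCC1=O
F6 | step 18 | (6R)-allylic alcohol | C=C1CC[C@@H]2O[C@@]2(C)CC[C@@H]2C[C@@H](OC(=O)[C@H]2C)[C@@](C)(O)CC[C@H]1O
F7 | step 18 | (6R)-mesylate | C=C1CC[C@@H]2O[C@@]2(C)CC[C@@H]2C[C@@H](OC(=O)[C@H]2C)[C@@](C)(O)CC[C@H]1OS(C)(=O)=O
F8 | step 18 | (6S)-2-methoxyprop-2-yl peroxide | C=C1CC[C@@H]2O[C@@]2(C)CC[C@@H]2C[C@@H](OC(=O)[C@H]2C)[C@@](C)(O)CC[C@@H]1OOC(C)(C)OC
F9 | step 16 | C4′ carboxylic acid | C1[C@@H]2O[C@@]2(C)CC[C@]2(C(O)=O)C[C@@H](OC(=O)C2)[C@@](C)(O)CC/C=C(C)/C1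
F10 | step 16 | Barton ester | C1[C@@H]2O[C@@]2(C)CC[C@]2(C(=O)ON3C=CC=CC3=S)C[C@@H](OC(=O)C2)[C@@](C)(O)CC/C=C(C)/C1
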